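**Remark.** Chromone locants (O1, C2–C4, C4a, C5–C8, C8a) and primed locants for ring B are used. The 3'-hydroxyl is carried as a benzyl ether so that one BCl3 treatment frees both phenols at the end.

## Retrosynthetic overview

- Psiadiarabicin (5,3'-dihydroxy-6,7,2',4',5'-pentamethoxyflavone) comes from flavone 20 by cleavage of the 5-methyl and 3'-benzyl ethers. Ring C, the only ring made, is closed before that by 6-endo addition of the phenol of ynone 19 to the alkyne (O1–C2).
- The plan rests on ring A: C8a (bearing O1) and C4a (bearing the C4 carbonyl) are neighbours, and C4a has the C5 oxygen on its other side. That oxygen/acyl pair next to an alkoxy group is what a 3-alkoxyaryne gives when it inserts into a carboxylic acid C–O bond.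
- Key disconnection: O1–C8a and C4–C4a, leading to 3,4,5-trimethoxybenzyne (from silyl triflate 5) and arylpropiolic acid 16.
- Triflate 5 comes from 3,4,5-trimethoxyphenol (bromination, then silylation, retro-Brook shift and triflation). Acid 16 comes from 2,6-dimethoxyphenol (benzylation, formylation, bromination, methoxylation, Corey–Fuchs homologation with CO2 quench).

Key step: step 9

## Route

**Step 1**
Reactants: 1 3,4,5-trimethoxyphenol
Product: 2 2-bromo-3,4,5-trimethoxyphenol
Conditions: NBS (1.0 equiv), CH2Cl2, −78 °C to 0 °C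
Reagents that add atoms: N-bromosuccinimide, O=C1CCC(=O)N1Br
Why: Electrophilic aromatic bromination of a phenol; the two free positions are equivalent and both ortho to the hydroxyl, so one equivalent of NBS at low temperature should give the monobromide.

**Step 2**
Reactants: 2 2-bromo-3,4,5-trimethoxyphenol
Product: 5 3,4,5-trimethoxy-2-(trimethylsilyl)phenyl trifluoromethanesulfonate, via aryl silyl ether 3 (not isolated), via lithium silylphenoxide 4 (not isolated)
Conditions: HMDS, THF, reflux, then evaporation; n-BuLi, THF, −100 °C to −80 °C; Tf2O, −100 °C to rt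
Reagents that add atoms: hexamethyldisilazane, C[Si](C)(C)N[Si](C)(C)C; trifluoromethanesulfonic anhydride, O=S(=O)(OS(=O)(=O)C(F)(F)F)C(F)(F)F
Why: O-silylation, then bromine–lithium exchange sets off a 1,3 O-to-C silyl shift (retro-Brook rearrangement) to phenoxide 4, which Tf2O traps; this is the standard one-pot route from ortho-bromophenols to ortho-silylaryl triflates.

**Step 3**
Reactants: 6 2,6-dimethoxyphenol
Product: 7 2-(benzyloxy)-1,3-dimethoxybenzene
Conditions: BnBr, K2CO3, DMF, 60 °C
Reagents that add atoms: benzyl bromide, BrCc1ccccc1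
Why: Williamson ether synthesis on the hindered but acidic phenol.

**Step 4**
Reactants: 7 2-(benzyloxy)-1,3-dimethoxybenzene
Product: 8 3-(benzyloxy)-2,4-dimethoxybenzaldehyde
Conditions: POCl3, DMF, 80 °C; then ice-water
Reagents that add atoms: N,N-dimethylformamide, CN(C)C=O; water, O
Why: Vilsmeier–Haack formylation; as with 1,2,3-trimethoxybenzene, attack should occur ortho to one methoxyl and para to the other (the two such positions are equivalent) and not para to the twisted central benzyloxy group.

**Step 5**
Reactants: 8 3-(benzyloxy)-2,4-dimethoxybenzaldehyde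
Product: 9 3-(benzyloxy)-5-bromo-2,4-dimethoxybenzaldehyde
Conditions: NBS, DMF, rt
Reagents that add atoms: N-bromosuccinimide, O=C1CCC(=O)N1Br
Why: Electrophilic aromatic bromination; C5 is ortho to the 4-methoxyl, para to the 2-methoxyl and meta to the formyl group, whereas C6 is ortho to the formyl group and is not activated by a methoxyl.

**Step 6**
Reactants: 9 3-(benzyloxy)-5-bromo-2,4-dimethoxybenzaldehyde
Product: 12 3-(benzyloxy)-2,4,5-trimethoxybenzaldehyde, via bromo dimethyl acetal 10 (not isolated), via methoxy dimethyl acetal 11 (not isolated)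
Conditions: HC(OMe)3, TsOH (cat.), MeOH, reflux; then NaOMe, CuBr (cat.), DMF, 110 °C; then aq. HCl, THF, rt
Reagents that add atoms: sodium methoxide, [Na+].[O-]C; water, O
Why: The formyl group is masked in the same flask as its dimethyl acetal to keep it out of Cannizzaro-type reactions, a copper-catalysed Ullmann-type methoxylation replaces the bromide, and acidic work-up returns the aldehyde.

**Step 7**
Reactants: 12 3-(benzyloxy)-2,4,5-trimethoxybenzaldehyde
Product: 13 3-(benzyloxy)-1-(2,2-dibromovinyl)-2,4,5-trimethoxybenzene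
Conditions: CBr4, PPh3, Zn dust, CH2Cl2, 0 °C to rt
Reagents that add atoms: carbon tetrabromide, BrC(Br)(Br)Br
Why: First stage of the Corey–Fuchs reaction, a Wittig-type olefination of the aldehyde by dibromomethylenetriphenylphosphorane generated from CBr4, PPh3 and Zn.

**Step 8**
Reactants: 13 3-(benzyloxy)-1-(2,2-dibromovinyl)-2,4,5-trimethoxybenzene
Product: 16 3-[3-(benzyloxy)-2,4,5-trimethoxyphenyl]prop-2-ynoic acid, via bromoalkyne 14 (not isolated), via lithium acetylide 15 (not isolated)
Conditions: n-BuLi (2.1 equiv), THF, −78 °C; then CO2, −78 °C to rt; then aq. HCl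
Reagents that add atoms: carbon dioxide, O=C=O
Why: Second stage of the Corey–Fuchs reaction (dehydrobromination to 14, bromine–lithium exchange to 15) followed by carboxylation of the acetylide, which gives the propiolic acid directly.

**Step 9**
Reactants: 16 3-[3-(benzyloxy)-2,4,5-trimethoxyphenyl]prop-2-ynoic acid; 5 3,4,5-trimethoxy-2-(trimethylsilyl)phenyl trifluoromethanesulfonate
Product: 19 3-[3-(benzyloxy)-2,4,5-trimethoxyphenyl]-1-(2-hydroxy-4,5,6-trimethoxyphenyl)prop-2-yn-1-one, via cesium arylpropiolate 17 (not isolated), via 3,4,5-trimethoxybenzyne 18 (not isolated)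
Conditions: Cs2CO3 (1.0 equiv), THF, rt; then 5 (1.3 equiv), CsF, 18-crown-6, THF, 65 °C; then aq. HCl
Reagents that add atoms: none
Why: Fluoride removes the silyl group of 5 and triflate leaves, releasing aryne 18 (triple bond between the future C4a and C8a) slowly in the presence of preformed carboxylate 17. The carboxylate oxygen adds at the aryne carbon remote from the flanking methoxyl (future C8a), which places the developing negative charge on the future C4a next to the inductively withdrawing C5–O bond, the usual regiochemistry of 3-alkoxyarynes. The aryl anion then attacks the neighbouring ester carbonyl and the four-membered alkoxide so formed opens to the phenoxide of ynone 19, which makes O1–C8a and C4–C4a in one operation. The closest known reaction is the insertion of arynes into the C–O bond of carboxylic acids to give ortho-hydroxyaryl ketones (addition followed by an anionic Fries-type acyl shift). No ring is closed and no stereocenter is created; the selectivities needed are the regiochemistry of addition, secured by the C5 methoxyl beside the triple bond, and acyl transfer ahead of protonation, secured by the preformed cesium salt in dry aprotic THF and by the intramolecular nature of the shift. Crown-ether-solubilised fluoride allows a moderate temperature so that the phenoxide should not yet add to the ynone, and any portion that does gives 20, the product of step 10.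

**Step 10**
Reactants: 19 3-[3-(benzyloxy)-2,4,5-trimethoxyphenyl]-1-(2-hydroxy-4,5,6-trimethoxyphenyl)prop-2-yn-1-one
Product: 20 2-[3-(benzyloxy)-2,4,5-trimethoxyphenyl]-5,6,7-trimethoxy-4H-chromen-4-one
Conditions: DMAP (20 mol%), DMF, 40 °C
Reagents that add atoms: none
Why: Nucleophile-catalysed 6-endo oxa-Michael cyclisation of an ortho-hydroxyaryl ynone; DMAP adds to the alkyne terminus and the phenol displaces it by addition–elimination at C2, which should give the chromone and not the 5-exo aurone.

**Step 11**
Reactants: 20 2-[3-(benzyloxy)-2,4,5-trimethoxyphenyl]-5,6,7-trimethoxy-4H-chromen-4-one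
Product: 21 Psiadiarabicin, 5-hydroxy-2-(3-hydroxy-2,4,5-trimethoxyphenyl)-6,7-dimethoxy-4H-chromen-4-one
Conditions: BCl3, pentamethylbenzene, CH2Cl2, −78 °C to 0 °C; then H2O
Reagents that add atoms: none
Why: Lewis-acid ether cleavage; BCl3 with a cation scavenger removes the benzyl ether at low temperature, and on warming the boron chelated between the C4 carbonyl and the 5-methoxyl should cleave that peri methyl ether only.

## Compound list

1 | 3,4,5-trimethoxyphenol | COc1cc(O)cc(OC)c1OC | starting material
2 | 2-bromo-3,4,5-trimethoxyphenol | COc1cc(O)c(Br)c(OC)c1OC | intermediate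
3 | (2-bromo-3,4,5-trimethoxyphenoxy)trimethylsilane | C[Si](C)(C)Oc1cc(OC)c(OC)c(OC)c1Br | intermediate
4 | lithium 3,4,5-trimethoxy-2-(trimethylsilyl)phenoxide | [Li+].[O-]c1cc(OC)c(OC)c(OC)c1[Si](C)(C)C | intermediate
5 | 3,4,5-trimethoxy-2-(trimethylsilyl)phenyl trifluoromethanesulfonate | COc1cc(OS(=O)(=O)C(F)(F)F)c([Si](C)(C)C)c(OC)c1OC | intermediate
6 | 2,6-dimethoxyphenol | COc1cccc(OC)c1O | starting material
7 | 2-(benzyloxy)-1,3-dimethoxybenzene | COc1cccc(OC)c1OCc1ccccc1 | intermediate
8 | 3-(benzyloxy)-2,4-dimethoxybenzaldehyde | O=Cc1ccc(OC)c(OCc2ccccc2)c1OC | intermediate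
9 | 3-(benzyloxy)-5-bromo-2,4-dimethoxybenzaldehyde | O=Cc1cc(Br)c(OC)c(OCc2ccccc2)c1OC | intermediate
10 | 3-(benzyloxy)-1-bromo-5-(dimethoxymethyl)-2,4-dimethoxybenzene | COC(OC)c1cc(Br)c(OC)c(OCc2ccccc2)c1OC | intermediate
11 | 3-(benzyloxy)-1-(dimethoxymethyl)-2,4,5-trimethoxybenzene | COC(OC)c1cc(OC)c(OC)c(OCc2ccccc2)c1OC | intermediate
12 | 3-(benzyloxy)-2,4,5-trimethoxybenzaldehyde | O=Cc1cc(OC)c(OC)c(OCc2ccccc2)c1OC | intermediate
13 | 3-(benzyloxy)-1-(2,2-dibromovinyl)-2,4,5-trimethoxybenzene | BrC(Br)=Cc1cc(OC)c(OC)c(OCc2ccccc2)c1OC | intermediate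
14 | 3-(benzyloxy)-1-(bromoethynyl)-2,4,5-trimethoxybenzene | BrC#Cc1cc(OC)c(OC)c(OCc2ccccc2)c1OC | intermediate
15 | lithium [3-(benzyloxy)-2,4,5-trimethoxyphenyl]acetylide | [Li+].[C-]#Cc1cc(OC)c(OC)c(OCc2ccccc2)c1OC | intermediate
16 | 3-[3-(benzyloxy)-2,4,5-trimethoxyphenyl]prop-2-ynoic acid | O=C(O)C#Cc1cc(OC)c(OC)c(OCc2ccccc2)c1OC | intermediate
17 | cesium 3-[3-(benzyloxy)-2,4,5-trimethoxyphenyl]prop-2-ynoate | [Cs+].[O-]C(=O)C#Cc1cc(OC)c(OC)c(OCc2ccccc2)c1OC | intermediate
18 | 3,4,5-trimethoxybenzyne | COC1=C(OC)C(OC)=CC#C1 | intermediate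
19 | 3-[3-(benzyloxy)-2,4,5-trimethoxyphenyl]-1-(2-hydroxy-4,5,6-trimethoxyphenyl)prop-2-yn-1-one | COc1cc(O)c(C(=O)C#Cc2cc(OC)c(OC)c(OCc3ccccc3)c2OC)c(OC)c1OC | intermediate
20 | 2-[3-(benzyloxy)-2,4,5-trimethoxyphenyl]-5,6,7-trimethoxy-4H-chromen-4-one | COc1cc(-c2cc(=O)c3c(OC)c(OC)c(OC)cc3o2)c(OC)c(OCc2ccccc2)c1OC | intermediate
21 | Psiadiarabicin, 5-hydroxy-2-(3-hydroxy-2,4,5-trimethoxyphenyl)-6,7-dimethoxy-4H-chromen-4-one | COc1cc(-c2cc(=O)c3c(O)c(OC)c(OC)cc3o2)c(OC)c(O)c1OC | target

## Step count and risks

Total step count: 11. Longest linear sequence: 9 steps (steps 3 to 11, from 2,6-dimethoxyphenol).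

**Steps most likely to fail**

1. **Step 9 (aryne insertion).** The aryl anion may be protonated before the acyl shift, so that only the aryl ester forms. The propiolate may lose CO2 on heating, or the product phenoxide may be O-arylated by a second aryne. The fallback sets out from 1 and 12 and comes back at 20 by the classical chalcone route. Friedel–Crafts acetylation of 1 (AcOH, BF3·OEt2, 90 °C) should give 1-(2-hydroxy-4,5,6-trimethoxyphenyl)ethanone F1. Claisen–Schmidt condensation of this ketone with aldehyde 12 (KOH, EtOH, rt) should give (E)-3-[3-(benzyloxy)-2,4,5-trimethoxyphenyl]-1-(2-hydroxy-4,5,6-trimethoxyphenyl)prop-2-en-1-one F2. Oxidative cyclisation of the chalcone (I2 cat., DMSO, 120 °C) should then give flavone 20.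

2. **Step 6 (copper-catalysed methoxylation).** Substitution at the electron-rich, flanked bromide may be slow, with hydrodebromination competing. The fallback sets out from 9 and comes back at 12. Miyaura borylation (B2pin2, Pd(dppf)Cl2, KOAc, dioxane, 90 °C) should give 3-(benzyloxy)-2,4-dimethoxy-5-(4,4,5,5-tetramethyl-1,3,2-dioxaborolan-2-yl)benzaldehyde F3. Oxidation of the C–B bond (NaBO3·4H2O, THF–H2O, rt) should give 3-(benzyloxy)-5-hydroxy-2,4-dimethoxybenzaldehyde F4. O-Methylation (MeI, K2CO3, DMF, rt) should then give 12.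

3. **Step 11 (double ether cleavage).** Demethylation may continue at C6 or at the ring B methoxyls beside the freed 3'-oxygen, or the benzyl cation may alkylate C8. The fallback sets out from 20 and comes back at 21, with the two ethers removed by unrelated reactions. Hydrogenolysis (H2, Pd/C, EtOAc–MeOH, rt) should give 2-(3-hydroxy-2,4,5-trimethoxyphenyl)-5,6,7-trimethoxy-4H-chromen-4-one F5. Chelation-controlled demethylation of the 5-methoxyl alone (AlCl3, MeCN, 60 °C; then aq. HCl) should then give 21.

## Further compounds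

F1 | step 9 | 1-(2-hydroxy-4,5,6-trimethoxyphenyl)ethanone | CC(=O)c1c(O)cc(OC)c(OC)c1OC
F2 | step 9 | (E)-3-[3-(benzyloxy)-2,4,5-trimethoxyphenyl]-1-(2-hydroxy-4,5,6-trimethoxyphenyl)prop-2-en-1-one | COc1cc(O)c(C(=O)/C=C/c2cc(OC)c(OC)c(OCc3ccccc3)c2OC)c(OC)c1OC
F3 | step 6 | 3-(benzyloxy)-2,4-dimethoxy-5-(4,4,5,5-tetramethyl-1,3,2-dioxaborolan-2-yl)benzaldehyde | O=Cc1cc(B2OC(C)(C)C(C)(C)O2)c(OC)c(OCc2ccccc2)c1OC
F4 | step 6 | 3-(benzyloxy)-5-hydroxy-2,4-dimethoxybenzaldehyde | O=Cc1cc(O)c(OC)c(OCc2ccccc2)c1OC
F5 | step 11 | 2-(3-hydroxy-2,4,5-trimethoxyphenyl)-5,6,7-trimethoxy-4H-chromen-4-one | COc1cc(-c2cc(=O)c3c(OC)c(OC)c(OC)cc3o2)c(OC)c(O)c1OC
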